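**Retrosynthetic overview** (locants C1–C7a are those of the hexahydroindene core of the target)

1. Target 23 ⇐ methyl ester 22 (thiolate demethylation) ⇐ 21 ⇐ 20: the C1 ethyl group is put in by alkylating a bicyclic β-keto sulfone, and the sulfone is then removed reductively.
2. 20 ⇐ acyclic tetraene β-keto sulfone 19: one intramolecular [4+2] cycloaddition makes C3a–C7a and C4–C5, so the cyclopentanone and the cyclohexene form together in the same step; no ring exists before it.
3. The only fixed stereocentre in 19 is C3; the α-sulfonyl centre C1 is stereolabile and funnels through the matched transition state, so C3a, C7a, C4 and C5 are set in that one step.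
4. 19 ⇐ trienyl sulfone 7 + aldehyde 16 (C1–C2 bond by α-sulfonyl carbanion addition, then oxidation).
5. 7 ⇐ enone 1 + phosphonate 2 (vinylogous olefination, reduction, sulfonylation); 16 ⇐ (R)-Roche ester 8 + ylide 14 (Wittig).

Assumption: with both α-centres of the cyclopentanone epimerisable, the target's trans,trans arrangement (each α-alkyl group anti to the neighbouring ring-fusion substituent) is taken to be the thermodynamic one.

**Route**

Step 1
Reactants: 1 (E)-1-phenylpent-1-en-3-one; 2 ethyl (E)-4-(diethoxyphosphoryl)-3-methylbut-2-enoate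
Product: 4 ethyl (2E,4E,6E)-5-ethyl-3-methyl-7-phenylhepta-2,4,6-trienoate, via phosphonate sodium salt 3 (not isolated)
Conditions: NaH, THF, 0 °C; then 1, 0 to 25 °C; I2 (2 mol %), PhH, daylight, 25 °C; chromatography
Reagents that add atoms: none
Why: Vinylogous Horner–Wadsworth–Emmons olefination; the phosphonate carbanion adds 1,2 to the enone carbonyl and loses phosphate, the new double bonds form as E/Z mixtures, and iodine equilibration enriches the all-E isomer, which is separated (no stereocentre).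

Step 2
Reactants: 4 ethyl (2E,4E,6E)-5-ethyl-3-methyl-7-phenylhepta-2,4,6-trienoate
Product: 5 (2E,4E,6E)-5-ethyl-3-methyl-7-phenylhepta-2,4,6-trien-1-ol
Conditions: i-Bu2AlH (2.2 equiv), CH2Cl2, −78 to 0 °C
Reagents that add atoms: none
Why: 1,2-Reduction of a conjugated ester by an aluminium hydride gives the allylic alcohol without touching the polyene.

Step 3
Reactants: 5 (2E,4E,6E)-5-ethyl-3-methyl-7-phenylhepta-2,4,6-trien-1-ol
Product: 7 {[(2E,4E,6E)-5-ethyl-3-methyl-7-phenylhepta-2,4,6-trien-1-yl]sulfonyl}benzene, via trienyl bromide 6 (not isolated)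
Conditions: PBr3 (0.4 equiv), pyridine (cat.), Et2O, −20 °C; then PhSO2Na, DMF, 0 to 25 °C
Reagents that add atoms: sodium benzenesulfinate, [Na+].[O-]S(=O)c1ccccc1
Why: Bromination of the primary allylic alcohol followed by SN2 S-alkylation of the sulfinate gives the primary allylic sulfone with the triene geometry retained.

Step 4
Reactants: 8 methyl (R)-3-hydroxy-2-methylpropanoate
Product: 9 methyl (R)-2-methyl-3-[(triethylsilyl)oxy]propanoate
Conditions: Et3SiCl, imidazole, CH2Cl2, 0 °C
Reagents that add atoms: chlorotriethylsilane, CC[Si](CC)(CC)Cl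
Why: Standard O-silylation; the stereocentre (future C3) is untouched.

Step 5
Reactants: 9 methyl (R)-2-methyl-3-[(triethylsilyl)oxy]propanoate
Product: 10 (R)-2-methyl-3-[(triethylsilyl)oxy]propanal
Conditions: i-Bu2AlH (1.1 equiv), CH2Cl2, −78 °C; used at once
Reagents that add atoms: none
Why: Partial ester reduction stops at the aldehyde because the tetrahedral aluminium acetal is stable at −78 °C; the α-stereocentre survives if the aldehyde is not stored.

Step 6
Reactants: 11 methyl 2-bromobutanoate; 12 triphenylphosphine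
Product: 14 methyl 2-(triphenylphosphoranylidene)butanoate, via phosphonium bromide 13 (not isolated)
Conditions: PhMe, 90 °C; then NaOH (2 M aq.), CH2Cl2, 25 °C
Reagents that add atoms: none
Why: SN2 quaternisation of the phosphine and deprotonation of the salt give the stabilised ylide.

Step 7
Reactants: 10 (R)-2-methyl-3-[(triethylsilyl)oxy]propanal; 14 methyl 2-(triphenylphosphoranylidene)butanoate
Product: 15 methyl (2E,4S)-2-ethyl-4-methyl-5-[(triethylsilyl)oxy]pent-2-enoate
Conditions: CH2Cl2, 40 °C, 24 h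
Reagents that add atoms: none
Why: Wittig olefination with a stabilised ylide gives the (E)-trisubstituted enoate (ester trans to the branched chain); the neutral conditions leave the stereocentre intact.

Step 8
Reactants: 15 methyl (2E,4S)-2-ethyl-4-methyl-5-[(triethylsilyl)oxy]pent-2-enoate
Product: 16 methyl (2E,4S)-2-ethyl-4-methyl-5-oxopent-2-enoate
Conditions: (COCl)2, DMSO, CH2Cl2, −78 to −40 °C; i-Pr2NEt, −78 °C; cold pH 7 buffer; used at once
Reagents that add atoms: none
Why: Swern-type oxidative desilylation; chlorodimethylsulfonium cleaves the primary Et3Si–O bond and the alkoxysulfonium ylide collapses to the aldehyde, while the hindered base and cold quench protect the α-stereocentre.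

Step 9
Reactants: 7 {[(2E,4E,6E)-5-ethyl-3-methyl-7-phenylhepta-2,4,6-trien-1-yl]sulfonyl}benzene; 16 methyl (2E,4S)-2-ethyl-4-methyl-5-oxopent-2-enoate
Product: 18 methyl (2E,4S,7E,9E,11E)-2,10-diethyl-5-hydroxy-4,8-dimethyl-12-phenyl-6-(phenylsulfonyl)dodeca-2,7,9,11-tetraenoate (C5/C6 diastereomer mixture), via lithiated sulfone 17 (not isolated)
Conditions: n-BuLi, THF, −78 °C; then 16, −78 °C; AcOH, −78 °C
Reagents that add atoms: none
Why: Julia-type 1,2-addition of the α-lithio allylic sulfone through its α-carbon forms the C1–C2 bond; the carbinol and sulfonyl centres form without control, which does not matter because the first is oxidised and the second is stereolabile in the next step.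

Step 10
Reactants: 18 methyl (2E,4S,7E,9E,11E)-2,10-diethyl-5-hydroxy-4,8-dimethyl-12-phenyl-6-(phenylsulfonyl)dodeca-2,7,9,11-tetraenoate
Product: 20 methyl (3S,3aS,4R,5S,7aS)-4,5-diethyl-3,7-dimethyl-2-oxo-5-[(E)-2-phenylethenyl]-1-(phenylsulfonyl)-2,3,3a,4,5,7a-hexahydro-1H-indene-4-carboxylate (both C1 epimers), via β-keto sulfone 19 (not isolated)
Conditions: IBX (1.5 equiv), EtOAc, 75 °C, 3 h; filter; PhMe (0.01 M), BHT (5 mol %), 100 °C, 36 h
Reagents that add atoms: none
Why: IBX oxidation gives β-keto sulfone 19, whose type 1 intramolecular Diels–Alder reaction closes the five- and six-membered rings together; the C3 stereocentre (its H eclipsing the enoate plane to avoid A(1,3) strain with the C4 ethyl) sends the diene to the face anti to the C3 methyl, the ester-endo transition state gives the trans ring fusion and the cis ester/styryl relationship (C3a, C7a, C4, C5), and the α-sulfonyl centre equilibrates through the enol so all material reacts through the matched arrangement.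

Step 11
Reactants: 20 methyl (3S,3aS,4R,5S,7aS)-4,5-diethyl-3,7-dimethyl-2-oxo-5-[(E)-2-phenylethenyl]-1-(phenylsulfonyl)-2,3,3a,4,5,7a-hexahydro-1H-indene-4-carboxylate
Product: 21 methyl (3S,3aS,4R,5S,7aS)-1,4,5-triethyl-3,7-dimethyl-2-oxo-5-[(E)-2-phenylethenyl]-1-(phenylsulfonyl)-2,3,3a,4,5,7a-hexahydro-1H-indene-4-carboxylate (C1 configuration not assigned)
Conditions: K2CO3, EtI, DMF, 40 °C
Reagents that add atoms: iodoethane, CCI
Why: C-alkylation of the doubly stabilised β-keto sulfone enolate is regiospecific for C1; the configuration of the new quaternary centre is irrelevant because the sulfone is removed next.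

Step 12
Reactants: 21 methyl (3S,3aS,4R,5S,7aS)-1,4,5-triethyl-3,7-dimethyl-2-oxo-5-[(E)-2-phenylethenyl]-1-(phenylsulfonyl)-2,3,3a,4,5,7a-hexahydro-1H-indene-4-carboxylate
Product: 22 methyl (1S,3S,3aR,4R,5S,7aR)-1,4,5-triethyl-3,7-dimethyl-2-oxo-5-[(E)-2-phenylethenyl]-2,3,3a,4,5,7a-hexahydro-1H-indene-4-carboxylate
Conditions: SmI2 (2.5 equiv), THF–MeOH, −78 °C; then K2CO3, MeOH, 25 °C
Reagents that add atoms: none
Why: Single-electron reductive desulfonylation of the α-sulfonyl ketone gives a samarium enolate that is protonated, and base equilibration then places the C1 ethyl (and keeps the C3 methyl) trans to the neighbouring ring-fusion substituent.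

Step 13
Reactants: 22 methyl (1S,3S,3aR,4R,5S,7aR)-1,4,5-triethyl-3,7-dimethyl-2-oxo-5-[(E)-2-phenylethenyl]-2,3,3a,4,5,7a-hexahydro-1H-indene-4-carboxylate
Product: 23 (1S,3S,3aR,4R,5S,7aR)-1,4,5-triethyl-3,7-dimethyl-2-oxo-5-[(E)-2-phenylethenyl]-2,3,3a,4,5,7a-hexahydro-1H-indene-4-carboxylic acid
Conditions: NaSEt, DMF, 80 °C; then HCl (1 M aq.)
Reagents that add atoms: none
Why: SN2 O-demethylation by thiolate attacks the methyl group and so is unaffected by the two quaternary carbons shielding the acyl carbon; no stereocentre is touched and the α-centres stay in their equilibrium configuration.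

**Compound list**

1 | (E)-1-phenylpent-1-en-3-one | CCC(=O)/C=C/c1ccccc1 | starting material
2 | ethyl (E)-4-(diethoxyphosphoryl)-3-methylbut-2-enoate | CCOC(=O)/C=C(\C)CP(=O)(OCC)OCC | starting material
3 | sodium salt of the phosphonate carbanion of 2 | [Na+].CCOC(=O)/C=C(\C)[CH-]P(=O)(OCC)OCC | intermediate
4 | ethyl (2E,4E,6E)-5-ethyl-3-methyl-7-phenylhepta-2,4,6-trienoate | CCOC(=O)/C=C(C)/C=C(CC)/C=C/c1ccccc1 | intermediate
5 | (2E,4E,6E)-5-ethyl-3-methyl-7-phenylhepta-2,4,6-trien-1-ol | OC/C=C(C)/C=C(CC)/C=C/c1ccccc1 | intermediate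
6 | [(1E,3E,5E)-7-bromo-3-ethyl-5-methylhepta-1,3,5-trien-1-yl]benzene | BrC/C=C(C)/C=C(CC)/C=C/c1ccccc1 | intermediate
7 | {[(2E,4E,6E)-5-ethyl-3-methyl-7-phenylhepta-2,4,6-trien-1-yl]sulfonyl}benzene | O=S(=O)(C/C=C(C)/C=C(CC)/C=C/c1ccccc1)c1ccccc1 | intermediate
8 | methyl (R)-3-hydroxy-2-methylpropanoate | OC[C@@H](C)C(=O)OC | starting material
9 | methyl (R)-2-methyl-3-[(triethylsilyl)oxy]propanoate | CC[Si](CC)(CC)OC[C@@H](C)C(=O)OC | intermediate
10 | (R)-2-methyl-3-[(triethylsilyl)oxy]propanal | CC[Si](CC)(CC)OC[C@@H](C)C=O | intermediate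
11 | methyl 2-bromobutanoate (racemic) | CCC(Br)C(=O)OC | starting material
12 | triphenylphosphine | c1ccc(cc1)P(c1ccccc1)c1ccccc1 | starting material
13 | (1-methoxy-1-oxobutan-2-yl)triphenylphosphonium bromide | [Br-].CCC(C(=O)OC)[P+](c1ccccc1)(c1ccccc1)c1ccccc1 | intermediate
14 | methyl 2-(triphenylphosphoranylidene)butanoate | CCC(C(=O)OC)=P(c1ccccc1)(c1ccccc1)c1ccccc1 | intermediate
15 | methyl (2E,4S)-2-ethyl-4-methyl-5-[(triethylsilyl)oxy]pent-2-enoate | CC[Si](CC)(CC)OC[C@@H](C)/C=C(\CC)C(=O)OC | intermediate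
16 | methyl (2E,4S)-2-ethyl-4-methyl-5-oxopent-2-enoate | O=C[C@@H](C)/C=C(\CC)C(=O)OC | intermediate
17 | lithium salt of the α-sulfonyl carbanion of 7 | [Li+].O=S(=O)([CH-]/C=C(C)/C=C(CC)/C=C/c1ccccc1)c1ccccc1 | intermediate
18 | methyl (2E,4S,7E,9E,11E)-2,10-diethyl-5-hydroxy-4,8-dimethyl-12-phenyl-6-(phenylsulfonyl)dodeca-2,7,9,11-tetraenoate (C5/C6 diastereomer mixture) | OC([C@@H](C)/C=C(\CC)C(=O)OC)C(/C=C(C)/C=C(CC)/C=C/c1ccccc1)S(=O)(=O)c1ccccc1 | intermediate
19 | methyl (2E,4S,7E,9E,11E)-2,10-diethyl-4,8-dimethyl-5-oxo-12-phenyl-6-(phenylsulfonyl)dodeca-2,7,9,11-tetraenoate (C6 epimers interconvert) | O=C([C@@H](C)/C=C(\CC)C(=O)OC)C(/C=C(C)/C=C(CC)/C=C/c1ccccc1)S(=O)(=O)c1ccccc1 | intermediate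
20 | methyl (3S,3aS,4R,5S,7aS)-4,5-diethyl-3,7-dimethyl-2-oxo-5-[(E)-2-phenylethenyl]-1-(phenylsulfonyl)-2,3,3a,4,5,7a-hexahydro-1H-indene-4-carboxylate (C1 epimers) | O=S(=O)(c1ccccc1)C1C(=O)[C@@H](C)[C@H]2[C@H]1C(C)=C[C@@](/C=C/c1ccccc1)(CC)[C@]2(CC)C(=O)OC | intermediate
21 | methyl (3S,3aS,4R,5S,7aS)-1,4,5-triethyl-3,7-dimethyl-2-oxo-5-[(E)-2-phenylethenyl]-1-(phenylsulfonyl)-2,3,3a,4,5,7a-hexahydro-1H-indene-4-carboxylate (C1 not assigned) | CCC1(S(=O)(=O)c3ccccc3)C(=O)[C@@H](C)[C@H]2[C@H]1C(C)=C[C@@](/C=C/c1ccccc1)(CC)[C@]2(CC)C(=O)OC | intermediate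
22 | methyl (1S,3S,3aR,4R,5S,7aR)-1,4,5-triethyl-3,7-dimethyl-2-oxo-5-[(E)-2-phenylethenyl]-2,3,3a,4,5,7a-hexahydro-1H-indene-4-carboxylate | CC[C@@H]1C(=O)[C@@H](C)[C@H]2[C@H]1C(C)=C[C@@](/C=C/c1ccccc1)(CC)[C@]2(CC)C(=O)OC | intermediate
23 | (1S,3S,3aR,4R,5S,7aR)-1,4,5-triethyl-3,7-dimethyl-2-oxo-5-[(E)-2-phenylethenyl]-2,3,3a,4,5,7a-hexahydro-1H-indene-4-carboxylic acid | CC[C@@H]1C(=O)[C@@H](C)[C@H]2[C@H]1C(C)=C[C@@](/C=C/c1ccccc1)(CC)[C@]2(CC)C(=O)O | target

**Step count and risks**

Total: 13 steps. Longest linear sequence: 9 steps (8 → 9 → 10 → 15 → 16 → 18 → 20 → 21 → 22 → 23).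

Step 10 (oxidation and bicyclisation) is the most likely to fail. β-Keto sulfone 19 may tautomerise to the conjugated alkylidene isomer and lose its diene, and the endo/exo and facial selectivities are untested on this substrate. The fallback sets out from 19, this time made from 18 with Dess–Martin periodinane at 0 °C and isolated. The sulfone is removed before the cycloaddition with SmI2 in THF–MeOH at −78 °C, giving methyl (2E,4S,7E,9E,11E)-2,10-diethyl-4,8-dimethyl-5-oxo-12-phenyldodeca-2,7,9,11-tetraenoate F1. Heating F1 in toluene at 110 °C gives, under control by C3 alone, methyl (3S,3aR,4R,5S,7aS)-4,5-diethyl-3,7-dimethyl-2-oxo-5-[(E)-2-phenylethenyl]-2,3,3a,4,5,7a-hexahydro-1H-indene-4-carboxylate F2. Kinetic deprotonation of the C1 methylene with LiN(i-Pr)2 at −78 °C, alkylation with EtI in THF–DMPU and equilibration with K2CO3 in MeOH bring the material back at 22.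

Step 1 (vinylogous olefination of the enone) is the second risk: conjugate addition can compete, and the 2E/2Z and 4E/4Z isomers may be hard to separate. The fallback sets out from 1 and replaces olefination by addition and dehydration. A zinc-mediated vinylogous Reformatsky reaction with ethyl (E)-4-bromo-3-methylbut-2-enoate (Zn, THF, reflux) gives ethyl (2E,6E)-5-ethyl-5-hydroxy-3-methyl-7-phenylhepta-2,6-dienoate F3. Acid-catalysed dehydration into conjugation (TsOH, PhH, 60 °C) and the same iodine equilibration return to 4.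

Step 9 (sulfone carbanion addition) is the third risk: the delocalised carbanion may react at a remote position, and the addition is reversible. The fallback sets out from 16 (with 7) and changes the union from addition–oxidation to acylation. Pinnick oxidation (NaClO2, NaH2PO4, 2-methyl-2-butene, t-BuOH–H2O) gives (2S,3E)-4-(methoxycarbonyl)-2-methylhex-3-enoic acid F4. Carbonyldiimidazole in THF converts F4 into methyl (2E,4S)-2-ethyl-5-(1H-imidazol-1-yl)-4-methyl-5-oxopent-2-enoate F5. Adding F5 to two equivalents of 17 at −78 °C gives the β-keto sulfone directly and rejoins the route at 19, which is then heated as in step 10.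

**Further compounds**

F1 | step 10 | methyl (2E,4S,7E,9E,11E)-2,10-diethyl-4,8-dimethyl-5-oxo-12-phenyldodeca-2,7,9,11-tetraenoate | O=C([C@@H](C)/C=C(\CC)C(=O)OC)C/C=C(C)/C=C(CC)/C=C/c1ccccc1
F2 | step 10 | methyl (3S,3aR,4R,5S,7aS)-4,5-diethyl-3,7-dimethyl-2-oxo-5-[(E)-2-phenylethenyl]-2,3,3a,4,5,7a-hexahydro-1H-indene-4-carboxylate | C1C(=O)[C@@H](C)[C@H]2[C@H]1C(C)=C[C@@](/C=C/c1ccccc1)(CC)[C@]2(CC)C(=O)OC
F3 | step 1 | ethyl (2E,6E)-5-ethyl-5-hydroxy-3-methyl-7-phenylhepta-2,6-dienoate (racemic) | CCOC(=O)/C=C(\C)CC(O)(CC)/C=C/c1ccccc1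
F4 | step 9 | (2S,3E)-4-(methoxycarbonyl)-2-methylhex-3-enoic acid | OC(=O)[C@@H](C)/C=C(\CC)C(=O)OC
F5 | step 9 | methyl (2E,4S)-2-ethyl-5-(1H-imidazol-1-yl)-4-methyl-5-oxopent-2-enoate | O=C([C@@H](C)/C=C(\CC)C(=O)OC)n1ccnc1
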